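## Retrosynthetic overview

1. The oxirane is made last: hydroxyl-directed epoxidation of the C8=C9 alkene from the face of the free C6 hydroxyl, with unmasking of the phenol in the same flask.
2. Key C–O step: the tertiary 4-O-aroyl / free 6α-OH pattern comes from a ring-fused tertiary aldol (4β-hydroxy-6-ketone) and a silyl-masked 4-hydroxybenzaldehyde by an Evans–Tishchenko-type acyl-transfer reduction. This makes the ester C–O bond on the hindered oxygen and sets C6.
3. The tertiary aldol comes from oxidation of a 4,6-diol whose seven-membered ring is closed by ring-closing metathesis (C8=C9).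
4. The diene comes from isopropyl addition to a 2,3,3-trisubstituted cyclopentanone, itself made by copper-catalysed asymmetric conjugate methylation / aldol of 3-allylcyclopentenone (sets C1 and C5).
5. Ring order: the five-membered ring is in the starting enone, the seven-membered ring is closed second, the oxirane third.

Assumption: position labels follow daucane numbering (C1 = methyl-bearing ring-fusion carbon, C4 = isopropyl carbinol carbon, C5 = ring-fusion CH, C6 = secondary carbinol, C8/C9 = oxirane carbons), and the ligand antipode in step 3 is the one that gives the R quaternary centre.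

## Route

Step 1
Reactants: 1 3-ethoxycyclopent-2-en-1-one
Product: 3 3-(prop-2-en-1-yl)cyclopent-2-en-1-one, via 1-allyl-3-ethoxycyclopent-2-en-1-ol 2 (not isolated)
Conditions: allylMgBr (1.2 equiv), THF, −20 to 0 °C; then 1 M HCl, 0 °C, 10 min
Reagents that add atoms: allylmagnesium bromide, C=CC[Mg]Br; water, O
Why: Stork–Danheiser sequence, in which the Grignard reagent adds 1,2 to the vinylogous ester and cold dilute acid hydrolyses the enol-ether carbinol with transposition to the β-allyl enone (kept cold and brief so the skipped diene does not move into conjugation); no stereocentre is formed.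

Step 2
Reactants: 4 3-methylbut-3-en-1-ol
Product: 5 3-methylbut-3-enal
Conditions: Dess–Martin periodinane, pyridine, CH2Cl2, 0 °C to rt; pentane/silica plug, used at once as a cold Et2O solution
Reagents that add atoms: none
Why: Dess–Martin oxidation under buffered, non-basic conditions gives the β,γ-unsaturated aldehyde without migration of the 1,1-disubstituted alkene into conjugation.

Step 3
Reactants: 3 3-(prop-2-en-1-yl)cyclopent-2-en-1-one; 5 3-methylbut-3-enal
Product: 7 (2S,3R)-2-(1-hydroxy-3-methylbut-3-en-1-yl)-3-methyl-3-(prop-2-en-1-yl)cyclopentan-1-one as a mixture of carbinol epimers, via dimethylaluminium enolate 6 (not isolated)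
Conditions: Cu(O2CC4H3S) (copper thiophene-2-carboxylate, 5 mol%), chiral biphenol-derived bis(1-arylethyl)amine phosphoramidite (10 mol%), Me3Al (1.3 equiv), Et2O, −30 °C; then 5 (2.5 equiv), −78 to −40 °C; aq. Rochelle salt
Reagents that add atoms: trimethylaluminium, C[Al](C)C
Why: Copper-catalysed asymmetric conjugate addition of Me3Al to a β-substituted cyclopentenone sets the C1 quaternary centre (R) by ligand control and gives the regiodefined aluminium enolate, whose aldol addition takes the aldehyde on the face anti to the larger allyl group so that the C5 side chain is cis to the C1 methyl; the weakly basic aluminium enolate adds to the enolisable aldehyde instead of deprotonating it, and the C6 epimer mixture is erased in step 6.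

Step 4
Reactants: 7 (2S,3R)-2-(1-hydroxy-3-methylbut-3-en-1-yl)-3-methyl-3-(prop-2-en-1-yl)cyclopentan-1-one
Product: 8 (1R,2S,3R)-2-(1-hydroxy-3-methylbut-3-en-1-yl)-3-methyl-1-(propan-2-yl)-3-(prop-2-en-1-yl)cyclopentan-1-ol (carbinol epimers in the side chain)
Conditions: i-PrMgCl (3 equiv), LaCl3·2LiCl (30 mol%), THF, −40 to 0 °C; then H2O
Reagents that add atoms: isopropylmagnesium chloride, CC(C)[Mg]Cl
Why: Lanthanum-promoted Grignard 1,2-addition suppresses enolisation, reduction and retro-aldol of the metal aldolate, and the nucleophile attacks the cyclopentanone face anti to the adjacent C5 side chain, giving the 4β tertiary alcohol (C4 R) cis to that side chain.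

Step 5
Reactants: 8 (1R,2S,3R)-2-(1-hydroxy-3-methylbut-3-en-1-yl)-3-methyl-1-(propan-2-yl)-3-(prop-2-en-1-yl)cyclopentan-1-ol
Product: 9 (3R,3aS,8aR)-6,8a-dimethyl-3-(propan-2-yl)-1,2,3,3a,4,5,8,8a-octahydroazulene-3,4-diol (mixture of C4-azulene = C6-daucane epimers)
Conditions: second-generation Grubbs catalyst (H2IMes)(PCy3)Cl2Ru=CHPh (5 mol%), CH2Cl2 (0.005 M), 40 °C
Reagents that add atoms: none
Why: Ring-closing metathesis between the allyl group and the 1,1-disubstituted alkene closes the seven-membered ring as the trisubstituted C8=C9 alkene with loss of ethene; free hydroxyls are tolerated, and the trans ring fusion is already fixed by the C1/C5 configuration from step 3.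

Step 6
Reactants: 9 (3R,3aS,8aR)-6,8a-dimethyl-3-(propan-2-yl)-1,2,3,3a,4,5,8,8a-octahydroazulene-3,4-diol
Product: 10 (3R,3aR,8aR)-3-hydroxy-6,8a-dimethyl-3-(propan-2-yl)-2,3,3a,5,8,8a-hexahydroazulen-4(1H)-one
Conditions: Dess–Martin periodinane, pyridine, CH2Cl2, 0 °C
Reagents that add atoms: none
Why: Dess–Martin oxidation touches only the secondary alcohol, so both C6 epimers converge on one tertiary aldol under buffered conditions that avoid retro-aldol, dehydration, C5 epimerisation and conjugation of the β,γ-alkene.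

Step 7
Reactants: 10 (3R,3aR,8aR)-3-hydroxy-6,8a-dimethyl-3-(propan-2-yl)-2,3,3a,5,8,8a-hexahydroazulen-4(1H)-one; 11 4-[(tert-butyldimethylsilyl)oxy]benzaldehyde
Product: 12 (3R,3aS,4S,8aR)-4-hydroxy-6,8a-dimethyl-3-(propan-2-yl)-1,2,3,3a,4,5,8,8a-octahydroazulen-3-yl 4-[(tert-butyldimethylsilyl)oxy]benzoate
Conditions: SmI2 (0.3 equiv), 11 (5 equiv), THF, −10 °C, dark; cold pH 7 phosphate buffer
Reagents that add atoms: none
Why: Proposed new method: the trivalent samarium alkoxide of the tertiary C4–OH adds to the aryl aldehyde to give a hemiacetal, samarium bridges the hemiacetal oxygen and the C6 carbonyl, and an intramolecular hydride shift through a six-membered chair transition state delivers H to the C6 face on the side of C4 (β), so the new hydroxyl is 6α (anti to O4, C6 S) and the aroyl group stays on the tertiary oxygen without ever passing through the free diol; only the 4β-OH isomer (O4 cis to C6 on the five-membered ring) can reach the ketone, and the irreversible hydride transfer drains any reversible retro-aldol opening; the closest known reaction is the Evans–Tishchenko reduction of secondary β-hydroxy ketones with SmI2 and an aldehyde, and what is new is a tertiary ring-fusion aldol as the hemiacetal donor, a β,γ-unsaturated ketone as acceptor, and a silyl-masked phenolic aldehyde that installs the natural acyl group itself (the silyl ether is needed because a free phenol would quench the samarium alkoxide).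

Step 8
Reactants: 12 (3R,3aS,4S,8aR)-4-hydroxy-6,8a-dimethyl-3-(propan-2-yl)-1,2,3,3a,4,5,8,8a-octahydroazulen-3-yl 4-[(tert-butyldimethylsilyl)oxy]benzoate
Product: 14 (3R,3aS,4S,6R,7S,8aR)-6,7-epoxy-4-hydroxy-6,8a-dimethyl-3-(propan-2-yl)decahydroazulen-3-yl 4-hydroxybenzoate (target CNP0264773.1), via silyl-protected epoxide 13 (not isolated)
Conditions: VO(acac)2 (5 mol%), t-BuOOH (1.5 equiv), CH2Cl2, 0 °C to rt; then Bu4NF/AcOH (1:1), THF, 0 °C
Reagents that add atoms: tert-butyl hydroperoxide, CC(C)(C)OO
Why: Hydroxyl-directed epoxidation with VO(acac)2/t-BuOOH delivers oxygen from the vanadium-bound homoallylic 6α-alkoxide to the α face of the C8=C9 alkene, setting C8 (R) and C9 (S) cis to the C6 hydroxyl while the silyl ether shields the phenol from the oxidant; buffered fluoride then cleaves only the aryl silyl ether without acyl migration or oxirane opening.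

## Compound list

1 | 3-ethoxycyclopent-2-en-1-one | CCOC1=CC(=O)CC1 | starting material
2 | 1-allyl-3-ethoxycyclopent-2-en-1-ol (racemic; present as its magnesium alkoxide) | CCOC1=CC(O)(CC=C)CC1 | intermediate
3 | 3-(prop-2-en-1-yl)cyclopent-2-en-1-one | C=CCC1=CC(=O)CC1 | intermediate
4 | 3-methylbut-3-en-1-ol | CC(=C)CCO | starting material
5 | 3-methylbut-3-enal | CC(=C)CC=O | intermediate
6 | dimethylaluminium (3R)-3-methyl-3-(prop-2-en-1-yl)cyclopent-1-en-1-olate | C[Al](C)OC1=C[C@@](C)(CC=C)CC1 | intermediate
7 | (2S,3R)-2-(1-hydroxy-3-methylbut-3-en-1-yl)-3-methyl-3-(prop-2-en-1-yl)cyclopentan-1-one, side chain cis to the ring methyl, carbinol epimers | O=C1CC[C@](C)(CC=C)[C@H]1C(O)CC(C)=C | intermediate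
8 | (1R,2S,3R)-2-(1-hydroxy-3-methylbut-3-en-1-yl)-3-methyl-1-(propan-2-yl)-3-(prop-2-en-1-yl)cyclopentan-1-ol, tertiary OH cis to the side chain, carbinol epimers | CC(C)[C@]1(O)CC[C@](C)(CC=C)[C@H]1C(O)CC(C)=C | intermediate
9 | (3R,3aS,8aR)-6,8a-dimethyl-3-(propan-2-yl)-1,2,3,3a,4,5,8,8a-octahydroazulene-3,4-diol, trans-fused, epimers at the secondary carbinol | CC(C)[C@]1(O)CC[C@]2(C)CC=C(C)CC(O)[C@H]21 | intermediate
10 | (3R,3aR,8aR)-3-hydroxy-6,8a-dimethyl-3-(propan-2-yl)-2,3,3a,5,8,8a-hexahydroazulen-4(1H)-one (4β-hydroxydauc-8-en-6-one) | CC(C)[C@]1(O)CC[C@]2(C)CC=C(C)CC(=O)[C@H]21 | intermediate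
11 | 4-[(tert-butyldimethylsilyl)oxy]benzaldehyde | O=Cc1ccc(O[Si](C)(C)C(C)(C)C)cc1 | starting material
12 | (3R,3aS,4S,8aR)-4-hydroxy-6,8a-dimethyl-3-(propan-2-yl)-1,2,3,3a,4,5,8,8a-octahydroazulen-3-yl 4-[(tert-butyldimethylsilyl)oxy]benzoate | CC(C)[C@]1(OC(=O)c2ccc(O[Si](C)(C)C(C)(C)C)cc2)CC[C@]2(C)CC=C(C)C[C@H](O)[C@H]21 | intermediate
13 | (3R,3aS,4S,6R,7S,8aR)-6,7-epoxy-4-hydroxy-6,8a-dimethyl-3-(propan-2-yl)decahydroazulen-3-yl 4-[(tert-butyldimethylsilyl)oxy]benzoate | CC(C)[C@]1(OC(=O)c2ccc(O[Si](C)(C)C(C)(C)C)cc2)CC[C@]2(C)C[C@@H]3O[C@]3(C)C[C@H](O)[C@H]21 | intermediate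
14 | (3R,3aS,4S,6R,7S,8aR)-6,7-epoxy-4-hydroxy-6,8a-dimethyl-3-(propan-2-yl)decahydroazulen-3-yl 4-hydroxybenzoate (8α,9α-epoxy-6α-hydroxydaucan-4β-yl 4-hydroxybenzoate) | CC(C)[C@]1(OC(=O)c2ccc(O)cc2)CC[C@]2(C)C[C@@H]3O[C@]3(C)C[C@H](O)[C@H]21 | target

## Step count and risks

Total steps: 8. Longest linear sequence: 7 (steps 1, 3, 4, 5, 6, 7, 8); step 2 is a one-step side branch.

The three steps most likely to fail:

**Step 3 (asymmetric conjugate methylation / aluminium-enolate aldol).** The risks are the enantioselectivity on an allyl-bearing cyclopentenone, sluggish aldol of an aluminium enolate next to a quaternary centre, and modest facial control at C5 (methyl versus allyl); the minor C5 epimer would be removed at 8. The fallback sets out from 3 and separates the two C–C bond formations. The same copper-catalysed Me3Al addition is quenched with Me3SiOTf to give the isolated silyl enol ether [(3R)-3-methyl-3-(prop-2-en-1-yl)cyclopent-1-en-1-yl]oxy(trimethyl)silane F1. A Mukaiyama aldol of this with 5 (BF3·OEt2, CH2Cl2, −78 °C), through an open transition state, then comes back to the route at 7.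

**Step 4 (isopropyl addition).** A secondary Grignard reagent may reduce or enolise the ketone, and facial selectivity on the monocyclic ketone is not guaranteed. The fallback sets out from 7. Ring-closing metathesis is run first (second-generation Grubbs catalyst) to give the trans-fused bicyclic hydroxy ketone (3aS,8aR)-4-hydroxy-6,8a-dimethyl-2,3a,4,5,8,8a-hexahydroazulen-3(1H)-one F2, in which the angular methyl blocks the β face of the carbonyl. The smaller, non-reducing sp2 nucleophile isopropenylmagnesium bromide (LaCl3·2LiCl) then gives the isopropenyl carbinol (3S,3aS,8aR)-6,8a-dimethyl-3-(prop-1-en-2-yl)-1,2,3,3a,4,5,8,8a-octahydroazulene-3,4-diol F3. Selective hydrogenation of its 1,1-disubstituted alkene over the ring trisubstituted alkene with RhCl(PPh3)3/H2 comes back to the route at 9.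

**Step 7 (the proposed tertiary-aldol Tishchenko esterification).** The risks are slow hemiacetal formation at the hindered tertiary alkoxide, retro-aldol opening followed by intermolecular aldol with the aldehyde, and migration of the acyl group from the tertiary to the secondary oxygen if the samarium alkoxide of the product is left warm. The fallback uses known chemistry and sets out from 10:
- Evans–Saksena reduction with Me4NBH(OAc)3 (MeCN/AcOH, −30 °C), with hydride delivered from boron bound to the tertiary hydroxyl, gives the anti diol (3R,3aS,4S,8aR)-6,8a-dimethyl-3-(propan-2-yl)-1,2,3,3a,4,5,8,8a-octahydroazulene-3,4-diol F4.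
- 4-Methoxybenzyl trichloroacetimidate with La(OTf)3 (cat.) etherifies only the secondary hydroxyl to give the 4-methoxybenzyl ether F5.
- The tertiary alkoxide (KN(SiMe3)2, THF, −78 °C) is acylated with 4-[(tert-butyldimethylsilyl)oxy]benzoyl chloride F6 (made from the commercial acid with oxalyl chloride) to give the fully protected ester F7.
- DDQ (CH2Cl2/pH 7 buffer) removes the 4-methoxybenzyl group and comes back to the route at 12.

## Further compounds

F1 | step 3 | [(3R)-3-methyl-3-(prop-2-en-1-yl)cyclopent-1-en-1-yl]oxy(trimethyl)silane | C[Si](C)(C)OC1=C[C@@](C)(CC=C)CC1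
F2 | step 4 | (3aS,8aR)-4-hydroxy-6,8a-dimethyl-2,3a,4,5,8,8a-hexahydroazulen-3(1H)-one (carbinol epimers) | O=C1CC[C@]2(C)CC=C(C)CC(O)[C@H]21
F3 | step 4 | (3S,3aS,8aR)-6,8a-dimethyl-3-(prop-1-en-2-yl)-1,2,3,3a,4,5,8,8a-octahydroazulene-3,4-diol (carbinol epimers) | CC(=C)[C@]1(O)CC[C@]2(C)CC=C(C)CC(O)[C@H]21
F4 | step 7 | (3R,3aS,4S,8aR)-6,8a-dimethyl-3-(propan-2-yl)-1,2,3,3a,4,5,8,8a-octahydroazulene-3,4-diol | CC(C)[C@]1(O)CC[C@]2(C)CC=C(C)C[C@H](O)[C@H]21
F5 | step 7 | (3R,3aS,4S,8aR)-4-[(4-methoxybenzyl)oxy]-6,8a-dimethyl-3-(propan-2-yl)-1,2,3,3a,4,5,8,8a-octahydroazulen-3-ol | CC(C)[C@]1(O)CC[C@]2(C)CC=C(C)C[C@H](OCc3ccc(OC)cc3)[C@H]21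
F6 | step 7 | 4-[(tert-butyldimethylsilyl)oxy]benzoyl chloride | O=C(Cl)c1ccc(O[Si](C)(C)C(C)(C)C)cc1
F7 | step 7 | (3R,3aS,4S,8aR)-4-[(4-methoxybenzyl)oxy]-6,8a-dimethyl-3-(propan-2-yl)-1,2,3,3a,4,5,8,8a-octahydroazulen-3-yl 4-[(tert-butyldimethylsilyl)oxy]benzoate | CC(C)[C@]1(OC(=O)c2ccc(O[Si](C)(C)C(C)(C)C)cc2)CC[C@]2(C)CC=C(C)C[C@H](OCc3ccc(OC)cc3)[C@H]21
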